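The numbers are those of an exercise; what happens was integrated by code.

Take gamma as the earlier run: theta and zeta are its neighbours, each with one charge fed slowly instead.

    starting material + free catalyst ⇌ catalyst intermediate A (K1 = 2.0 × 10⁵ L mol⁻¹, k1 = 2.0 × 10⁵ L mol⁻¹ s⁻¹)
    catalyst intermediate A → free catalyst + target (k2 = 200 s⁻¹)
    second substrate + free catalyst ⇌ catalyst intermediate B (K3 = 1800 L mol⁻¹, k3 = 2.4 × 10⁶ L mol⁻¹ s⁻¹)
    catalyst intermediate B → free catalyst + second product (k4 = 1500 s⁻¹)
    starting material → decomposition product (k5 = 5.8 × 10⁻⁵ s⁻¹)
    target → over-reaction product (k6 = 0.017 s⁻¹)
    starting material + target → side product (k7 = 23 L mol⁻¹ s⁻¹)

| flask | starting material | second substrate | free catalyst | time | remark |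
|---|---|---|---|---|---|
| gamma | 0.50 mM | 1.00 mM | 1.6 µM | 40 s | everything together at the start |
| theta | 0.50 mM (fed, over 30 s) | 1.00 mM | 1.6 µM | 40 s | all else is in the flask from the start; the feed brings no volume worth counting |
| zeta | 0.50 mM | 1.00 mM (fed, over 30 s) | 1.6 µM | 40 s | all else is in the flask from the start; the feed brings no volume worth counting |

- percentages count the starting material that a species holds: one side product counts as two
- run time (gamma): 40 s

- the best flask by amount of target, in percent of the starting material charged; "all alike" if 1.5 percentage points covers them all (gamma / theta / zeta / all alike)
- amount of target at the end, in percent of the starting material charged, gamma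
- amount of target at the end, in percent of the starting material charged, theta
- amount of target at the end, in percent of the starting material charged, zeta

**First instants.** Count turnovers. In gamma each catalyst must make 312 turnovers of starting material and 625 of second substrate. At the full release rates of 200 s⁻¹ and 1500 s⁻¹ these take 1.56 s and 0.417 s. Together that is far shorter than the target's life of 58.8 s against over-reaction.

**The middle.** Capture of starting material runs at 100 s⁻¹ per catalyst at full charge, half of the release rate of 200 s⁻¹, so the two are of like size at first and part of the catalyst sits in catalyst intermediate A. As starting material falls, capture falls with it while release stays, and free catalyst becomes the resting state. Starting material then falls pseudo-first-order, with a clearing time of 3.12 s. In theta the same clearing time holds the standing starting material near 10.4% of the charge during the feed, and the target is born evenly over those 30 s. In zeta the feed ties up hardly any of the catalyst in catalyst intermediate B, so starting material clears with the same clearing time.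

**The end.** In gamma and zeta the target is born about one clearing time in, so it waits 36.9 s. This waiting time, the mean span from a target's birth to the reading, is the quantity to carry. In theta birth comes half the feed later, so the wait is 21.9 s. Survival is the exponential of minus the over-reaction constant times the wait: 53.4% for gamma and zeta, 68.9% for theta. Take from these what the side reaction costs, and expect theta to be best.

**The outcome.** The forecast gives 52.2%, 68% and 52% for gamma, theta and zeta, with theta best, on the ground that “Feeding the starting material makes the target form later and keeps its exposure shorter”. The flasks hold 52.4%, 67.2% and 52.1%, and theta is best.

**Wait again.** The survival figures stand 1.0 percentage point above gamma and 1.7 points above theta, where the side product holds 3.86% and 3.04%. Now read zeta later, at 150 s, with nothing else changed. The clearing time stays, so the wait grows to 147 s and survival falls to 8.23%. That neighbouring flask holds 8.03% of target.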